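**Retrosynthetic overview**
1. Tomentodiplacone B ⇐ (one flask: buffered fluoride, then mild aqueous acid) a (2S)-flavanone whose 4'-OH is a TIPS ether and whose 7-OH is masked as a 1-arylvinyl ether.
2. Ring C, the only ring made in the route (rings A and B are bought), is closed by forming the C3–C4 bond: enantioselective rhodium-catalysed 6-endo hydroacylation of an achiral 2-formylaryl 1-arylvinyl ether. The same event sets C2, the only stereocentre.
3. Enabling feature: C2 carries both O1 and ring B, so at the alkene oxidation level it is a 1,1-disubstituted enol ether O1–C2(=C3H2)–ring B ortho to the C4 formyl group on ring A; the C5–OH hydrogen bond to the formyl oxygen turns the formyl C–H toward that alkene.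
4. The bis(enol ether) aldehyde ⇐ C-alkylated phloroglucinaldehyde + 2 racemic bromohydrin (double Mitsunobu at 4-O and 6-O, double E2). The second enol ether is a temporary 7-O protecting group, so 4-OH and 6-OH need not be told apart.
5. C-alkylated phloroglucinaldehyde ⇐ 2,4,6-trihydroxybenzaldehyde + the C10 allylic bromide, made from geranyl acetate by epoxide-to-allylic-alcohol transposition (selenide opening, selenoxide elimination).

Key step: step 10

Remark on the chemistry: the sense of induction of the bisphosphine in step 10 cannot be predicted with certainty for this new substrate class; the DTBM-SEGPHOS enantiomer that gives the (2S) product is assigned by a test reaction.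

**Route**

Step 1
Reactants: 1 geranyl acetate
Product: 2 (2E)-6,7-epoxy-3,7-dimethyloct-2-en-1-yl acetate (racemic)
Conditions: mCPBA (1.05 equiv), CH2Cl2, 0 °C
Reagents that add atoms: meta-chloroperoxybenzoic acid, O=C(OO)c1cccc(Cl)c1
Why: Peracid epoxidation (Prilezhaev reaction) should select the electron-rich 6,7-alkene over the 2,3-alkene deactivated by the allylic acetate; the epoxide stereocentre is racemic and is erased in step 3.

Step 2
Reactants: 2 (2E)-6,7-epoxy-3,7-dimethyloct-2-en-1-yl acetate
Product: 3 (2E)-6,7-epoxy-3,7-dimethyloct-2-en-1-ol (racemic)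
Conditions: K2CO3 (cat.), MeOH, rt
Reagents that add atoms: none
Why: Base-catalysed transesterification removes the acetate and leaves the trisubstituted epoxide intact, so that no ester meets the borohydride and selenolate of the next step.

Step 3
Reactants: 3 (2E)-6,7-epoxy-3,7-dimethyloct-2-en-1-ol
Product: 6 (2E,5E)-3,7-dimethylocta-2,5-diene-1,7-diol, via hydroxy selenide 4 (not isolated), via selenoxide 5 (not isolated)
Conditions: (PhSe)2, NaBH4, EtOH, rt to reflux; then 30% H2O2, THF, 0 °C to rt
Reagents that add atoms: none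
Why: Selenolate should open the epoxide by SN2 attack at the less substituted C6, and the selenoxide can only eliminate syn toward the C5 hydrogens, giving the (E)-disubstituted alkene next to the tertiary alcohol (epoxide-to-allylic-alcohol transposition by selenoxide elimination).

Step 4
Reactants: 6 (2E,5E)-3,7-dimethylocta-2,5-diene-1,7-diol
Product: 8 (3E,6E)-8-bromo-2,6-dimethylocta-3,6-dien-2-ol, via allylic mesylate 7 (not isolated)
Conditions: MsCl (1.05 equiv), Et3N, THF, −40 °C; then LiBr, THF, −40 to 0 °C; used crude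
Reagents that add atoms: lithium bromide, [Li+].[Br-]
Why: Sulfonylation should select the primary allylic over the tertiary hydroxyl at low temperature, and bromide displaces the allylic mesylate by SN2 with the (E)-trisubstituted alkene retained.

Step 5
Reactants: 9 2,4,6-trihydroxybenzaldehyde (2 equiv); 8 (3E,6E)-8-bromo-2,6-dimethylocta-3,6-dien-2-ol
Product: 10 2,4,6-trihydroxy-3-[(2E,5E)-7-hydroxy-3,7-dimethylocta-2,5-dien-1-yl]benzaldehyde
Conditions: DBU (1.1 equiv), THF, 0 °C to rt
Reagents that add atoms: none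
Why: C-alkylation of a phloroglucinol-type phenoxide with an allylic bromide, as known for prenyl and geranyl bromides with acylphloroglucinols; C3 and C5 are equivalent, so only one C-regioisomer can form, and excess aldehyde should limit double alkylation.

Step 6
Reactants: 11 2-methoxy-4-vinylphenol
Product: 12 (2-methoxy-4-vinylphenoxy)triisopropylsilane
Conditions: TIPSCl, imidazole, DMF, rt
Reagents that add atoms: chlorotriisopropylsilane, CC(C)[Si](Cl)(C(C)C)C(C)C
Why: Standard phenol silylation; the bulky TIPS ether is chosen to survive KOtBu in step 9, where a free para-phenoxide would expel the aryloxide as a quinone methide.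

Step 7
Reactants: 12 (2-methoxy-4-vinylphenoxy)triisopropylsilane
Product: 13 2-bromo-1-[3-methoxy-4-(triisopropylsilyloxy)phenyl]ethan-1-ol (racemic)
Conditions: NBS (1.05 equiv), acetone/H2O, 0 °C, dark
Reagents that add atoms: N-bromosuccinimide, O=C1CCC(=O)N1Br; water, O
Why: Bromohydrin formation: water should open the bromonium ion at the benzylic carbon stabilised by the electron-rich arene (Markovnikov); a racemate suffices because this stereocentre is erased in step 9.

Step 8
Reactants: 10 2,4,6-trihydroxy-3-[(2E,5E)-7-hydroxy-3,7-dimethylocta-2,5-dien-1-yl]benzaldehyde; 13 2-bromo-1-[3-methoxy-4-(triisopropylsilyloxy)phenyl]ethan-1-ol (2.4 equiv)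
Product: 14 4,6-bis{2-bromo-1-[3-methoxy-4-(triisopropylsilyloxy)phenyl]ethoxy}-2-hydroxy-3-[(2E,5E)-7-hydroxy-3,7-dimethylocta-2,5-dien-1-yl]benzaldehyde (mixture of diastereomers)
Conditions: PPh3, DIAD (2.6 equiv each), THF, 0 °C to rt
Reagents that add atoms: none
Why: Double Mitsunobu etherification: the acidic 4-OH and the unhindered 6-OH should react, while the 2-OH, flanked by the side chain and hydrogen-bonded to the formyl oxygen, stays free; the tertiary alcohol is inert and the two new stereocentres are of no consequence.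

Step 9
Reactants: 14 4,6-bis{2-bromo-1-[3-methoxy-4-(triisopropylsilyloxy)phenyl]ethoxy}-2-hydroxy-3-[(2E,5E)-7-hydroxy-3,7-dimethylocta-2,5-dien-1-yl]benzaldehyde
Product: 15 2-hydroxy-3-[(2E,5E)-7-hydroxy-3,7-dimethylocta-2,5-dien-1-yl]-4,6-bis({1-[3-methoxy-4-(triisopropylsilyloxy)phenyl]ethenyl}oxy)benzaldehyde
Conditions: KOtBu (5 equiv), THF, −40 to 0 °C; pH 7 buffer quench; Et3N-deactivated silica
Reagents that add atoms: none
Why: Twofold E2 dehydrobromination of the beta-bromo ethers, whose only beta-hydrogen is benzylic and alpha to oxygen, should give the two 1-aryloxystyrene units; the aldehyde has no alpha-hydrogen and is deactivated as the ortho-phenoxide.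

Step 10
Reactants: 15 2-hydroxy-3-[(2E,5E)-7-hydroxy-3,7-dimethylocta-2,5-dien-1-yl]-4,6-bis({1-[3-methoxy-4-(triisopropylsilyloxy)phenyl]ethenyl}oxy)benzaldehyde
Product: 16 (2S)-5-hydroxy-6-[(2E,5E)-7-hydroxy-3,7-dimethylocta-2,5-dien-1-yl]-2-[3-methoxy-4-(triisopropylsilyloxy)phenyl]-7-({1-[3-methoxy-4-(triisopropylsilyloxy)phenyl]ethenyl}oxy)-2,3-dihydro-4H-chromen-4-one
Conditions: [Rh(cod)Cl]2 (5 mol%), DTBM-SEGPHOS (10 mol%, one enantiomer, that leading to (2S)-16), Na[B(3,5-(CF3)2C6H3)4] (10 mol%), degassed THF (0.02 M), 60 °C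
Reagents that add atoms: none
Why: Proposed new method: the cationic bisphosphine complex of monovalent rhodium should insert into the formyl C–H bond, bind the ortho-tethered 1,1-disubstituted enol ether and transfer hydride to the aryl- and oxygen-bearing carbon (future C2), which places rhodium on the terminal CH2 (future C3) in a seven-membered acyl–alkyl metallacycle of trivalent rhodium; C–C reductive elimination then forges C3–C4. The closest known reaction type is the rhodium-catalysed endo-selective, enantioselective intramolecular hydroacylation of ortho-allylbenzaldehydes bearing a 1,1-disubstituted alkene (giving 3-substituted tetralones), together with ether-assisted rhodium hydroacylations to benzo-fused oxacycles; an aryl 1-arylvinyl ether as the alkene partner is the new element. Ring C closes in the 6-endo-trig mode. The C2 stereocentre arises in the hydride transfer to one face of the enol ether and is under catalyst control by the chiral bisphosphine, the substrate being achiral. The step needs endo over 5-exo closure, cyclisation over decarbonylation and reaction of the ortho enol ether only: 1,1-disubstitution makes the exo path end in a tertiary alkyl–rhodium that would have to form a quaternary carbon, the C5–OH hydrogen bond to the formyl oxygen turns the formyl C–H toward the O1 tether, and the para enol ether and the side-chain alkenes cannot reach the acyl–rhodium centre intramolecularly. The behaviour of rhodium alkyls with a beta-oxygen in hydroformylation of enol ethers suggests that beta-aryloxide elimination should not outrun reductive elimination.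

Step 11
Reactants: 16 (2S)-5-hydroxy-6-[(2E,5E)-7-hydroxy-3,7-dimethylocta-2,5-dien-1-yl]-2-[3-methoxy-4-(triisopropylsilyloxy)phenyl]-7-({1-[3-methoxy-4-(triisopropylsilyloxy)phenyl]ethenyl}oxy)-2,3-dihydro-4H-chromen-4-one
Product: 18 tomentodiplacone B, (2S)-5,7-dihydroxy-2-(4-hydroxy-3-methoxyphenyl)-6-[(2E,5E)-7-hydroxy-3,7-dimethylocta-2,5-dien-1-yl]-2,3-dihydro-4H-chromen-4-one, via desilylated enol ether 17 (not isolated)
Conditions: TBAF (2.2 equiv), AcOH (3 equiv), THF, 0 °C; then 10% aq. citric acid, THF, rt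
Reagents that add atoms: none
Why: Acetic-acid-buffered fluoride should cleave both aryl silyl ethers without base-induced ring opening (racemisation) of the flavanone, and the freed para-hydroxyphenyl enol ether is then hydrolysed by mild aqueous acid (enol ether hydrolysis), under which the tertiary allylic alcohol and C2 should survive.

**Compound list**
1 | geranyl acetate | CC(=O)OC/C=C(\C)CCC=C(C)C | starting material
2 | (2E)-6,7-epoxy-3,7-dimethyloct-2-en-1-yl acetate (racemic) | CC(=O)OC/C=C(\C)CCC1OC1(C)C | intermediate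
3 | (2E)-6,7-epoxy-3,7-dimethyloct-2-en-1-ol (racemic) | OC/C=C(\C)CCC1OC1(C)C | intermediate
4 | (2E)-3,7-dimethyl-6-(phenylselanyl)oct-2-ene-1,7-diol (racemic, not isolated) | OC/C=C(\C)CCC([Se]c1ccccc1)C(C)(C)O | intermediate
5 | (2E)-3,7-dimethyl-6-(phenylseleninyl)oct-2-ene-1,7-diol (not isolated) | OC/C=C(\C)CCC([Se](=O)c1ccccc1)C(C)(C)O | intermediate
6 | (2E,5E)-3,7-dimethylocta-2,5-diene-1,7-diol | OC/C=C(\C)C/C=C/C(C)(C)O | intermediate
7 | (2E,5E)-7-hydroxy-3,7-dimethylocta-2,5-dien-1-yl methanesulfonate (not isolated) | CS(=O)(=O)OC/C=C(\C)C/C=C/C(C)(C)O | intermediate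
8 | (3E,6E)-8-bromo-2,6-dimethylocta-3,6-dien-2-ol | BrC/C=C(\C)C/C=C/C(C)(C)O | intermediate
9 | 2,4,6-trihydroxybenzaldehyde | O=Cc1c(O)cc(O)cc1O | starting material
10 | 2,4,6-trihydroxy-3-[(2E,5E)-7-hydroxy-3,7-dimethylocta-2,5-dien-1-yl]benzaldehyde | O=Cc1c(O)c(C/C=C(\C)C/C=C/C(C)(C)O)c(O)cc1O | intermediate
11 | 2-methoxy-4-vinylphenol | COc1cc(C=C)ccc1O | starting material
12 | (2-methoxy-4-vinylphenoxy)triisopropylsilane | COc1cc(C=C)ccc1O[Si](C(C)C)(C(C)C)C(C)C | intermediate
13 | 2-bromo-1-[3-methoxy-4-(triisopropylsilyloxy)phenyl]ethan-1-ol (racemic) | COc1cc(C(O)CBr)ccc1O[Si](C(C)C)(C(C)C)C(C)C | intermediate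
14 | 4,6-bis{2-bromo-1-[3-methoxy-4-(triisopropylsilyloxy)phenyl]ethoxy}-2-hydroxy-3-[(2E,5E)-7-hydroxy-3,7-dimethylocta-2,5-dien-1-yl]benzaldehyde (mixture of diastereomers) | O=Cc1c(O)c(C/C=C(\C)C/C=C/C(C)(C)O)c(OC(CBr)c2ccc(O[Si](C(C)C)(C(C)C)C(C)C)c(OC)c2)cc1OC(CBr)c1ccc(O[Si](C(C)C)(C(C)C)C(C)C)c(OC)c1 | intermediate
15 | 2-hydroxy-3-[(2E,5E)-7-hydroxy-3,7-dimethylocta-2,5-dien-1-yl]-4,6-bis({1-[3-methoxy-4-(triisopropylsilyloxy)phenyl]ethenyl}oxy)benzaldehyde | O=Cc1c(O)c(C/C=C(\C)C/C=C/C(C)(C)O)c(OC(=C)c2ccc(O[Si](C(C)C)(C(C)C)C(C)C)c(OC)c2)cc1OC(=C)c1ccc(O[Si](C(C)C)(C(C)C)C(C)C)c(OC)c1 | intermediate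
16 | (2S)-5-hydroxy-6-[(2E,5E)-7-hydroxy-3,7-dimethylocta-2,5-dien-1-yl]-2-[3-methoxy-4-(triisopropylsilyloxy)phenyl]-7-({1-[3-methoxy-4-(triisopropylsilyloxy)phenyl]ethenyl}oxy)-2,3-dihydro-4H-chromen-4-one | COc1cc([C@@H]2CC(=O)c3c(cc(OC(=C)c4ccc(O[Si](C(C)C)(C(C)C)C(C)C)c(OC)c4)c(C/C=C(\C)C/C=C/C(C)(C)O)c3O)O2)ccc1O[Si](C(C)C)(C(C)C)C(C)C | intermediate
17 | (2S)-5-hydroxy-2-(4-hydroxy-3-methoxyphenyl)-7-{[1-(4-hydroxy-3-methoxyphenyl)ethenyl]oxy}-6-[(2E,5E)-7-hydroxy-3,7-dimethylocta-2,5-dien-1-yl]-2,3-dihydro-4H-chromen-4-one (not isolated) | COc1cc([C@@H]2CC(=O)c3c(cc(OC(=C)c4ccc(O)c(OC)c4)c(C/C=C(\C)C/C=C/C(C)(C)O)c3O)O2)ccc1O | intermediate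
18 | tomentodiplacone B, (2S)-5,7-dihydroxy-2-(4-hydroxy-3-methoxyphenyl)-6-[(2E,5E)-7-hydroxy-3,7-dimethylocta-2,5-dien-1-yl]-2,3-dihydro-4H-chromen-4-one | COc1cc([C@@H]2CC(=O)c3c(cc(O)c(C/C=C(\C)C/C=C/C(C)(C)O)c3O)O2)ccc1O | target

**Step count and risks**

Total step count: 11. Longest linear sequence: 9 steps (steps 1 to 5, then 8 to 11); steps 6 and 7 form the short side branch.

Steps most likely to fail:

1. Step 10 (proposed new method). The acyl rhodium hydride may decarbonylate, may close in the exo sense, may move the double bonds of the skipped diene into conjugation, or the hydride transfer may show poor facial selectivity. The fallback sets the stereocentre before ring closure and forms the same C3–C4 bond by known carbene catalysis; it sets out from 13 and 10 and comes back at 18.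
   - Dess–Martin oxidation of 13 gives 2-bromo-1-[3-methoxy-4-(triisopropylsilyloxy)phenyl]ethan-1-one F1.
   - Corey–Bakshi–Shibata reduction of F1 ((S)-2-methyl-CBS-oxazaborolidine, BH3·SMe2) gives (1S)-2-bromo-1-[3-methoxy-4-(triisopropylsilyloxy)phenyl]ethan-1-ol F2.
   - 10 is silylated at its most acidic 4-OH (TIPSCl, imidazole) to 2,6-dihydroxy-3-[(2E,5E)-7-hydroxy-3,7-dimethylocta-2,5-dien-1-yl]-4-(triisopropylsilyloxy)benzaldehyde F3.
   - Mitsunobu coupling of F3 with F2 at the unhindered 6-OH, with inversion, gives 6-{(1R)-2-bromo-1-[3-methoxy-4-(triisopropylsilyloxy)phenyl]ethoxy}-2-hydroxy-3-[(2E,5E)-7-hydroxy-3,7-dimethylocta-2,5-dien-1-yl]-4-(triisopropylsilyloxy)benzaldehyde F4.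
   - A thiazolium-derived N-heterocyclic carbene (3-benzyl-5-(2-hydroxyethyl)-4-methylthiazolium chloride, DBU, toluene) turns the aldehyde into its Breslow intermediate, which displaces the primary bromide intramolecularly. This is the known carbene-catalysed SN2 closure of 2-(2-haloethoxy)benzaldehydes to chroman-4-ones, and it leaves the stereocentre untouched. It gives (2S)-5-hydroxy-6-[(2E,5E)-7-hydroxy-3,7-dimethylocta-2,5-dien-1-yl]-2-[3-methoxy-4-(triisopropylsilyloxy)phenyl]-7-(triisopropylsilyloxy)-2,3-dihydro-4H-chromen-4-one F5.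
   - TBAF/AcOH in THF at 0 °C then gives 18.

2. Step 5. The ambident phenoxide may be alkylated at oxygen or twice at carbon, and the unprotected allylic bromide may decompose before it is consumed. The fallback replaces the SN2 alkylation by a Tsuji–Trost C-allylation; it sets out from 6 and 9 and comes back at 10.
   - The primary hydroxyl of 6 is selectively converted (ClCO2Me, pyridine, CH2Cl2, −20 °C) into (2E,5E)-7-hydroxy-3,7-dimethylocta-2,5-dien-1-yl methyl carbonate F6.
   - F6 is ionised by Pd(PPh3)4 in THF at rt to a pi-allyl complex, with methoxide released as the base.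
   - The soft ring carbon of 9 should attack the less hindered allyl terminus to give 10; the tertiary allylic alcohol is not ionised by zerovalent palladium under these neutral conditions.

3. Step 8. The electron-rich benzylic alkoxyphosphonium may ionise (elimination, C-alkylation of ring A), and the second etherification may occur at the hindered 2-OH instead of the 6-OH. The fallback installs the vinyl groups directly by C(sp2)–O coupling and bypasses 14 and step 9; it sets out from 12 and 10 and comes back at 15.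
   - Bromine addition to 12 (pyridinium tribromide, CH2Cl2, 0 °C) gives [4-(1,2-dibromoethyl)-2-methoxyphenoxy]triisopropylsilane F7.
   - DBU removes the benzylic hydrogen of F7 to give [4-(1-bromoethenyl)-2-methoxyphenoxy]triisopropylsilane F8.
   - Ullmann-type O-vinylation of 10 with F8 (CuI, N,N-dimethylglycine, Cs2CO3, 1,4-dioxane, 60 to 80 °C) at the 4-OH and 6-OH gives 15.

Further compounds
F1 | step 10 | 2-bromo-1-[3-methoxy-4-(triisopropylsilyloxy)phenyl]ethan-1-one | COc1cc(C(=O)CBr)ccc1O[Si](C(C)C)(C(C)C)C(C)C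
F2 | step 10 | (1S)-2-bromo-1-[3-methoxy-4-(triisopropylsilyloxy)phenyl]ethan-1-ol | O[C@H](CBr)c1ccc(O[Si](C(C)C)(C(C)C)C(C)C)c(OC)c1
F3 | step 10 | 2,6-dihydroxy-3-[(2E,5E)-7-hydroxy-3,7-dimethylocta-2,5-dien-1-yl]-4-(triisopropylsilyloxy)benzaldehyde | O=Cc1c(O)c(C/C=C(\C)C/C=C/C(C)(C)O)c(O[Si](C(C)C)(C(C)C)C(C)C)cc1O
F4 | step 10 | 6-{(1R)-2-bromo-1-[3-methoxy-4-(triisopropylsilyloxy)phenyl]ethoxy}-2-hydroxy-3-[(2E,5E)-7-hydroxy-3,7-dimethylocta-2,5-dien-1-yl]-4-(triisopropylsilyloxy)benzaldehyde | O=Cc1c(O)c(C/C=C(\C)C/C=C/C(C)(C)O)c(O[Si](C(C)C)(C(C)C)C(C)C)cc1O[C@@H](CBr)c1ccc(O[Si](C(C)C)(C(C)C)C(C)C)c(OC)c1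
F5 | step 10 | (2S)-5-hydroxy-6-[(2E,5E)-7-hydroxy-3,7-dimethylocta-2,5-dien-1-yl]-2-[3-methoxy-4-(triisopropylsilyloxy)phenyl]-7-(triisopropylsilyloxy)-2,3-dihydro-4H-chromen-4-one | COc1cc([C@@H]2CC(=O)c3c(cc(O[Si](C(C)C)(C(C)C)C(C)C)c(C/C=C(\C)C/C=C/C(C)(C)O)c3O)O2)ccc1O[Si](C(C)C)(C(C)C)C(C)C
F6 | step 5 | (2E,5E)-7-hydroxy-3,7-dimethylocta-2,5-dien-1-yl methyl carbonate | COC(=O)OC/C=C(\C)C/C=C/C(C)(C)O
F7 | step 8 | [4-(1,2-dibromoethyl)-2-methoxyphenoxy]triisopropylsilane | COc1cc(C(Br)CBr)ccc1O[Si](C(C)C)(C(C)C)C(C)C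
F8 | step 8 | [4-(1-bromoethenyl)-2-methoxyphenoxy]triisopropylsilane | COc1cc(C(Br)=C)ccc1O[Si](C(C)C)(C(C)C)C(C)C
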